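**Retrosynthetic overview**
1. The heterocycle is closed last (C1–C8a and C1–N bonds). N-Methylaminophenol 28 and acetaldehyde undergo an intramolecular phenolic Mannich reaction (Pictet–Spengler). The naphthyl group blocks the second ortho carbon, and C-3 directs C-1 to the trans arrangement.
2. The C5–C8' biaryl bond comes from a Suzuki–Miyaura coupling of aryl triflate 14 (fragment A) with naphthylboronic acid 26 (fragment B).
3. Fragment A starts from vanillin. O-Allylation, Dakin-type oxidation and Claisen rearrangement fix the 1,2,3,5-substitution pattern. Wacker oxidation and reductive amination with (R)-1-phenylethylamine then set C-3.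
4. Fragment B starts from 2-bromo-5-methoxybenzaldehyde. Stobbe condensation and cyclodehydration build the second naphthalene ring, then the ester becomes CH3 and Br becomes B(OH)2.
5. Ring order: the methyl-bearing naphthalene ring (step 10), then the biaryl bond (step 17), then the tetrahydropyridine ring (step 19).

Assumption: the SMILES fixes C-1 and C-3 (both R, 1,3-trans) but not the hindered 5,8' axis. The route controls the two stereocentres, and the two atropo-diastereomers formed in step 17 are separated at the end and assigned by NOE and CD.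

**Fragment A**

Step 1
Reactants: 1 vanillin; 2 allyl bromide
Product: 3 4-(allyloxy)-3-methoxybenzaldehyde
Conditions: K2CO3, acetone, reflux
Reagents that add atoms: none
Why: Williamson ether synthesis, in which the phenoxide displaces the allylic bromide (SN2) and the aldehyde is inert to K2CO3.

Step 2
Reactants: 3 4-(allyloxy)-3-methoxybenzaldehyde
Product: 5 4-(allyloxy)-3-methoxyphenol, via aryl formate 4 (not isolated)
Conditions: 30% aq H2O2 (1.3 equiv), H2SO4 (cat.), MeOH, rt
Reagents that add atoms: hydrogen peroxide, OO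
Why: Acid-catalysed Dakin-type (Baeyer–Villiger) oxidation, in which the electron-rich p-alkoxyaryl group migrates to give formate 4, methanol cleaves it in situ, and the unactivated allyl double bond is not epoxidised by H2O2.

Step 3
Reactants: 5 4-(allyloxy)-3-methoxyphenol
Product: 6 1-(allyloxy)-4-(benzyloxy)-2-methoxybenzene
Conditions: BnBr, K2CO3, DMF, rt
Reagents that add atoms: benzyl bromide, BrCc1ccccc1
Why: Williamson ether synthesis that masks the future 8-OH as a benzyl ether stable to heat, base, hydride and palladium coupling.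

Step 4
Reactants: 6 1-(allyloxy)-4-(benzyloxy)-2-methoxybenzene
Product: 7 2-allyl-4-(benzyloxy)-6-methoxyphenol
Conditions: PhNEt2, 200 °C, N2
Reagents that add atoms: none
Why: Aromatic Claisen rearrangement ([3,3]-sigmatropic shift, then tautomerisation), which can rearomatise only at the single free ortho carbon and so places the C3 chain, OH, OMe and OBn unambiguously.

Step 5
Reactants: 7 2-allyl-4-(benzyloxy)-6-methoxyphenol
Product: 8 2-allyl-4-(benzyloxy)-6-methoxyphenyl trifluoromethanesulfonate
Conditions: Tf2O, pyridine, CH2Cl2, 0 °C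
Reagents that add atoms: triflic anhydride, O=S(=O)(OS(=O)(=O)C(F)(F)F)C(F)(F)F
Why: O-Sulfonylation of the phenol, which creates the coupling handle and also prevents oxypalladation to a benzofuran in the next step.

Step 6
Reactants: 8 2-allyl-4-(benzyloxy)-6-methoxyphenyl trifluoromethanesulfonate
Product: 9 4-(benzyloxy)-2-methoxy-6-(2-oxopropyl)phenyl trifluoromethanesulfonate
Conditions: PdCl2 (10 mol %), CuCl (1 equiv), O2 (1 atm), DMF/H2O 7:1, rt
Reagents that add atoms: water, O
Why: Wacker–Tsuji oxidation, in which divalent palladium activates the terminal alkene for Markovnikov attack of water, CuCl/O2 reoxidise the metal, and the ligand-free catalyst leaves the hindered aryl triflate untouched at rt.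

Step 7
Reactants: 9 4-(benzyloxy)-2-methoxy-6-(2-oxopropyl)phenyl trifluoromethanesulfonate; 10 (R)-1-phenylethylamine
Product: 12 4-(benzyloxy)-2-methoxy-6-[(2R)-2-{[(1R)-1-phenylethyl]amino}propyl]phenyl trifluoromethanesulfonate, via ketimine 11 (not isolated)
Conditions: Ti(OiPr)4, THF, rt; then NaBH4, EtOH, −78 to −20 °C; chromatography, HCl salt recrystallised and free-based
Reagents that add atoms: none
Why: Auxiliary-controlled reductive amination, in which ketimine 11 holds its benzylic C–H eclipsed with C=N (allylic 1,3-strain) and hydride attacks anti to the phenyl group, so the like (R,R) amine is the major product (about 5:1, raised to >98:2 by purification) and C-3 of the target is set as R.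

Step 8
Reactants: 12 (R,R)-secondary amine
Product: 14 4-(benzyloxy)-2-methoxy-6-[(2R)-2-{methyl[(1R)-1-phenylethyl]amino}propyl]phenyl trifluoromethanesulfonate, via methyleneiminium ion 13 (not isolated)
Conditions: 37% aq HCHO, NaBH(OAc)3, ClCH2CH2Cl, rt
Reagents that add atoms: formaldehyde, C=O
Why: Reductive amination with formaldehyde installs the N-methyl group of the target without touching either stereocentre and leaves a robust tertiary amine for the coupling.

**Fragment B**

Step 9
Reactants: 15 2-bromo-5-methoxybenzaldehyde; 16 diethyl succinate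
Product: 17 (E)-4-(2-bromo-5-methoxyphenyl)-3-(ethoxycarbonyl)but-3-enoic acid
Conditions: KOtBu, tBuOH, reflux; aq HCl work-up
Reagents that add atoms: none
Why: Stobbe condensation (aldol addition, lactonisation, E1cB ring opening), which gives mainly the E half-ester with the aryl group cis to CH2CO2H, as ring closure requires.

Step 10
Reactants: 17 Stobbe half-ester
Product: 18 ethyl 4-acetoxy-8-bromo-5-methoxynaphthalene-2-carboxylate
Conditions: Ac2O, NaOAc, reflux
Reagents that add atoms: acetic anhydride, CC(=O)OC(C)=O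
Why: Cyclodehydration through the mixed anhydride (intramolecular Friedel–Crafts acylation), in which bromine blocks one ortho carbon so closure occurs at the carbon ortho to OMe, and the resulting naphthol is acetylated in situ.

Step 11
Reactants: 18 ethyl 4-acetoxy-8-bromo-5-methoxynaphthalene-2-carboxylate
Product: 19 ethyl 8-bromo-4-hydroxy-5-methoxynaphthalene-2-carboxylate
Conditions: NaOEt (1.1 equiv), EtOH, 0 °C to rt; aq HCl work-up
Reagents that add atoms: none
Why: Transesterification (ethanolysis) removes the activated aryl acetate selectively, and ethoxide cannot scramble the ethyl ester.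

Step 12
Reactants: 19 ethyl 8-bromo-4-hydroxy-5-methoxynaphthalene-2-carboxylate
Product: 20 ethyl 8-bromo-4,5-dimethoxynaphthalene-2-carboxylate
Conditions: MeI, K2CO3, acetone, reflux
Reagents that add atoms: iodomethane, CI
Why: Williamson O-methylation of the naphthoxide completes the 4,5-dimethoxy pattern.

Step 13
Reactants: 20 ethyl 8-bromo-4,5-dimethoxynaphthalene-2-carboxylate
Product: 21 (8-bromo-4,5-dimethoxynaphthalen-2-yl)methanol
Conditions: LiAlH4, THF, 0 °C
Reagents that add atoms: none
Why: Hydride reduction of the ester to the primary alcohol is fast at 0 °C, where the aryl bromide is not reduced.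

Step 14
Reactants: 21 (8-bromo-4,5-dimethoxynaphthalen-2-yl)methanol
Product: 22 1-bromo-7-(bromomethyl)-4,5-dimethoxynaphthalene
Conditions: PBr3 (0.4 equiv), CH2Cl2, 0 °C
Reagents that add atoms: phosphorus tribromide, BrP(Br)Br
Why: The benzylic alcohol is activated as a phosphite ester and displaced by bromide (SN2).

Step 15
Reactants: 22 1-bromo-7-(bromomethyl)-4,5-dimethoxynaphthalene
Product: 23 1-bromo-4,5-dimethoxy-7-methylnaphthalene
Conditions: LiBHEt3, THF, 0 °C
Reagents that add atoms: none
Why: SN2 hydride displacement of the benzylic bromide by the strongly nucleophilic borohydride is chemoselective over the sp2 C–Br bond.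

Step 16
Reactants: 23 1-bromo-4,5-dimethoxy-7-methylnaphthalene
Product: 26 (4,5-dimethoxy-7-methylnaphthalen-1-yl)boronic acid, via aryllithium 24 (not isolated), via lithium aryltrimethoxyborate 25 (not isolated)
Conditions: n-BuLi, THF, −78 °C; B(OMe)3, −78 °C to rt; 1 M HCl
Reagents that add atoms: trimethyl borate, COB(OC)OC; water, O
Why: Bromine–lithium exchange outruns any ortho-lithiation at −78 °C, and borate trapping followed by hydrolysis gives the boronic acid.

**Union and ring closure**

Step 17
Reactants: 14 aryl triflate (fragment A); 26 naphthylboronic acid (fragment B)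
Product: 27 (2R)-1-[5-(benzyloxy)-2-(4,5-dimethoxy-7-methylnaphthalen-1-yl)-3-methoxyphenyl]-N-methyl-N-[(1R)-1-phenylethyl]propan-2-amine (about 1:1 mixture of atropo-diastereomers)
Conditions: Pd(OAc)2 (5 mol %), SPhos (10 mol %), K3PO4 (3 equiv), toluene/H2O 10:1, 100 °C
Reagents that add atoms: none
Why: Suzuki–Miyaura coupling, in which the bulky electron-rich biarylphosphine lets zerovalent palladium insert into the di-ortho-substituted triflate and drives reductive elimination of the hindered biaryl, with neither stereocentre involved.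

Step 18
Reactants: 27 protected biaryl amine
Product: 28 4-(4,5-dimethoxy-7-methylnaphthalen-1-yl)-3-methoxy-5-[(2R)-2-(methylamino)propyl]phenol
Conditions: H2 (4 bar), Pd(OH)2/C, MeOH/AcOH 10:1, rt; aq NaHCO3
Reagents that add atoms: none
Why: Catalytic hydrogenolysis cleaves the two benzylic bonds (O–CH2Ph and N–CH(CH3)Ph) in one operation, while the homobenzylic C–N bond that carries the stereocentre is inert.

Step 19
Reactants: 28 N-methylaminophenol; 29 acetaldehyde
Product: 31 ancistrocongoline B with (1R,3R) configuration, via ethylideneiminium ion 30 (not isolated)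
Conditions: 29 (5 equiv), AcOH, 0.02 M, 50 °C, sealed tube; aq NaHCO3; preparative HPLC (removes minor cis isomer, separates the two atropo-diastereomers)
Reagents that add atoms: none
Why: Intramolecular phenolic Mannich reaction (Pictet–Spengler, 6-endo), in which iminium 30 is attacked by the only free carbon ortho to the side chain (ortho to OH, para to OMe, the other ortho carbon bearing the naphthyl group) through a half-chair with the C-3 methyl pseudo-equatorial and the new C-1 methyl pseudo-axial, away from N-methyl and the peri 8-OH, which gives the 1,3-trans (1R,3R) isomer, also the thermodynamic product under these reversible conditions.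

**Compound list**
1 | vanillin (4-hydroxy-3-methoxybenzaldehyde) | COc1cc(C=O)ccc1O | starting material
2 | allyl bromide | C=CCBr | starting material
3 | 4-(allyloxy)-3-methoxybenzaldehyde | C=CCOc1ccc(C=O)cc1OC | intermediate
4 | 4-(allyloxy)-3-methoxyphenyl formate | C=CCOc1ccc(OC=O)cc1OC | intermediate
5 | 4-(allyloxy)-3-methoxyphenol | C=CCOc1ccc(O)cc1OC | intermediate
6 | 1-(allyloxy)-4-(benzyloxy)-2-methoxybenzene | C=CCOc1ccc(OCc2ccccc2)cc1OC | intermediate
7 | 2-allyl-4-(benzyloxy)-6-methoxyphenol | C=CCc1cc(OCc2ccccc2)cc(OC)c1O | intermediate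
8 | 2-allyl-4-(benzyloxy)-6-methoxyphenyl trifluoromethanesulfonate | C=CCc1cc(OCc2ccccc2)cc(OC)c1OS(=O)(=O)C(F)(F)F | intermediate
9 | 4-(benzyloxy)-2-methoxy-6-(2-oxopropyl)phenyl trifluoromethanesulfonate | CC(=O)Cc1cc(OCc2ccccc2)cc(OC)c1OS(=O)(=O)C(F)(F)F | intermediate
10 | (R)-1-phenylethylamine | C[C@@H](N)c1ccccc1 | starting material
11 | ketimine of 9 with 10, (1R) at the phenylethyl carbon | CC(Cc1cc(OCc2ccccc2)cc(OC)c1OS(=O)(=O)C(F)(F)F)=N[C@H](C)c1ccccc1 | intermediate
12 | 4-(benzyloxy)-2-methoxy-6-[(2R)-2-{[(1R)-1-phenylethyl]amino}propyl]phenyl trifluoromethanesulfonate | COc1cc(OCc2ccccc2)cc(C[C@@H](C)N[C@H](C)c2ccccc2)c1OS(=O)(=O)C(F)(F)F | intermediate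
13 | N-methyleneiminium ion of 12, (R,R) | COc1cc(OCc2ccccc2)cc(C[C@@H](C)[N+](=C)[C@H](C)c2ccccc2)c1OS(=O)(=O)C(F)(F)F | intermediate
14 | 4-(benzyloxy)-2-methoxy-6-[(2R)-2-{methyl[(1R)-1-phenylethyl]amino}propyl]phenyl trifluoromethanesulfonate | COc1cc(OCc2ccccc2)cc(C[C@@H](C)N(C)[C@H](C)c2ccccc2)c1OS(=O)(=O)C(F)(F)F | intermediate
15 | 2-bromo-5-methoxybenzaldehyde | COc1ccc(Br)c(C=O)c1 | starting material
16 | diethyl succinate | CCOC(=O)CCC(=O)OCC | starting material
17 | (E)-4-(2-bromo-5-methoxyphenyl)-3-(ethoxycarbonyl)but-3-enoic acid | OC(=O)C/C(=C\c1cc(OC)ccc1Br)C(=O)OCC | intermediate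
18 | ethyl 4-acetoxy-8-bromo-5-methoxynaphthalene-2-carboxylate | CCOC(=O)c1cc(OC(C)=O)c2c(OC)ccc(Br)c2c1 | intermediate
19 | ethyl 8-bromo-4-hydroxy-5-methoxynaphthalene-2-carboxylate | CCOC(=O)c1cc(O)c2c(OC)ccc(Br)c2c1 | intermediate
20 | ethyl 8-bromo-4,5-dimethoxynaphthalene-2-carboxylate | CCOC(=O)c1cc(OC)c2c(OC)ccc(Br)c2c1 | intermediate
21 | (8-bromo-4,5-dimethoxynaphthalen-2-yl)methanol | OCc1cc(OC)c2c(OC)ccc(Br)c2c1 | intermediate
22 | 1-bromo-7-(bromomethyl)-4,5-dimethoxynaphthalene | BrCc1cc(OC)c2c(OC)ccc(Br)c2c1 | intermediate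
23 | 1-bromo-4,5-dimethoxy-7-methylnaphthalene | Cc1cc(OC)c2c(OC)ccc(Br)c2c1 | intermediate
24 | (4,5-dimethoxy-7-methylnaphthalen-1-yl)lithium | Cc1cc(OC)c2c(OC)ccc([Li])c2c1 | intermediate
25 | lithium (4,5-dimethoxy-7-methylnaphthalen-1-yl)trimethoxyborate | [Li+].CO[B-](OC)(OC)c1ccc(OC)c2c(OC)cc(C)cc12 | intermediate
26 | (4,5-dimethoxy-7-methylnaphthalen-1-yl)boronic acid | Cc1cc(OC)c2c(OC)ccc(B(O)O)c2c1 | intermediate
27 | (2R)-1-[5-(benzyloxy)-2-(4,5-dimethoxy-7-methylnaphthalen-1-yl)-3-methoxyphenyl]-N-methyl-N-[(1R)-1-phenylethyl]propan-2-amine | COc1cc(OCc2ccccc2)cc(C[C@@H](C)N(C)[C@H](C)c2ccccc2)c1-c1ccc(OC)c2c(OC)cc(C)cc12 | intermediate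
28 | 4-(4,5-dimethoxy-7-methylnaphthalen-1-yl)-3-methoxy-5-[(2R)-2-(methylamino)propyl]phenol | COc1cc(O)cc(C[C@@H](C)NC)c1-c1ccc(OC)c2c(OC)cc(C)cc12 | intermediate
29 | acetaldehyde | CC=O | starting material
30 | N-ethylidene-N-methyliminium ion of 28, (R) | COc1cc(O)cc(C[C@@H](C)[N+](C)=CC)c1-c1ccc(OC)c2c(OC)cc(C)cc12 | intermediate
31 | ancistrocongoline B, (1R,3R)-5-(4,5-dimethoxy-7-methylnaphthalen-1-yl)-6-methoxy-1,2,3-trimethyl-1,2,3,4-tetrahydroisoquinolin-8-ol | COc1cc(O)c2c(c1-c1ccc(OC)c3c(OC)cc(C)cc13)C[C@@H](C)N(C)[C@@H]2C | target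

**Step count**
- Total step count: 19.
- Longest linear sequence: 11 (steps 1–8, then 17–19). The branch of steps 9–16, then 17–19, is equally long.

**Steps most likely to fail**

The weakest point is step 17. The triflate is electron-rich and flanked on both sides, so oxidative addition is slow. Aqueous base can hydrolyse it, and the electron-rich boronic acid can protodeboronate. The fallback drops boron and base altogether. It sets out from bromide 23 and triflate 14 and comes back at 27.
- Bromide 23 is lithiated as in step 16 to aryllithium 24.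
- ZnCl2 transmetalates 24 to (4,5-dimethoxy-7-methylnaphthalen-1-yl)zinc chloride F3.
- F3 undergoes a Negishi coupling with 14 [Pd2(dba)3, RuPhos, LiCl, THF, 70 °C] to give 27, and boronic acid 26 is bypassed.

The second risk is step 7. Methyl and arylmethyl differ little in size, so hydride reduction of the ketimine may give a poor diastereomer ratio and heavy losses on purification. The fallback replaces auxiliary control by catalyst control plus inversion. It sets out from ketone 9 and comes back at amine 12.
- Ketone 9 is reduced with (R)-2-methyl-CBS-oxazaborolidine and BH3·SMe2 (or a Prelog-type alcohol dehydrogenase with iPrOH) to 4-(benzyloxy)-2-[(2S)-2-hydroxypropyl]-6-methoxyphenyl trifluoromethanesulfonate F1.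
- MsCl/Et3N converts it into 4-(benzyloxy)-2-methoxy-6-[(2S)-2-(methylsulfonyloxy)propyl]phenyl trifluoromethanesulfonate F2.
- SN2 displacement by amine 10 (3 equiv, MeCN, 70 °C) inverts the centre and gives 12. Any stereochemical leakage appears as a separable diastereomer.

The third risk is step 19. The small N-methyl group may not enforce a high trans:cis ratio, and acetaldehyde can self-condense with a secondary amine. The fallback runs the same type of ring closure on the bulkier N-(1-phenylethyl) amine and installs N-methyl last. It sets out from 12 and 26 and comes back at 31.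
- Coupling of 12 with 26 under the conditions of step 17 gives (2R)-1-[5-(benzyloxy)-2-(4,5-dimethoxy-7-methylnaphthalen-1-yl)-3-methoxyphenyl]-N-[(1R)-1-phenylethyl]propan-2-amine F4.
- Acetaldehyde 29 and TFA in CH2Cl2 (0 °C to rt) close the ring under stronger allylic strain from the large N-substituent. The product is (1R,3R)-8-(benzyloxy)-5-(4,5-dimethoxy-7-methylnaphthalen-1-yl)-6-methoxy-1,3-dimethyl-2-[(1R)-1-phenylethyl]-1,2,3,4-tetrahydroisoquinoline F5.
- Hydrogenolysis in the presence of formaldehyde (H2, Pd(OH)2/C, aq HCHO, MeOH) removes both benzylic groups and reductively methylates nitrogen to give 31.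

**Further compounds**
F1 | step 7 | 4-(benzyloxy)-2-[(2S)-2-hydroxypropyl]-6-methoxyphenyl trifluoromethanesulfonate | COc1cc(OCc2ccccc2)cc(C[C@H](C)O)c1OS(=O)(=O)C(F)(F)F
F2 | step 7 | 4-(benzyloxy)-2-methoxy-6-[(2S)-2-(methylsulfonyloxy)propyl]phenyl trifluoromethanesulfonate | COc1cc(OCc2ccccc2)cc(C[C@H](C)OS(C)(=O)=O)c1OS(=O)(=O)C(F)(F)F
F3 | step 17 | (4,5-dimethoxy-7-methylnaphthalen-1-yl)zinc chloride | Cc1cc(OC)c2c(OC)ccc([Zn]Cl)c2c1
F4 | step 19 | (2R)-1-[5-(benzyloxy)-2-(4,5-dimethoxy-7-methylnaphthalen-1-yl)-3-methoxyphenyl]-N-[(1R)-1-phenylethyl]propan-2-amine | COc1cc(OCc2ccccc2)cc(C[C@@H](C)N[C@H](C)c2ccccc2)c1-c1ccc(OC)c2c(OC)cc(C)cc12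
F5 | step 19 | (1R,3R)-8-(benzyloxy)-5-(4,5-dimethoxy-7-methylnaphthalen-1-yl)-6-methoxy-1,3-dimethyl-2-[(1R)-1-phenylethyl]-1,2,3,4-tetrahydroisoquinoline | COc1cc(OCc4ccccc4)c2c(c1-c1ccc(OC)c3c(OC)cc(C)cc13)C[C@@H](C)N([C@H](C)c1ccccc1)[C@@H]2C
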